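**Plan**

1. Ring A of the flavanone (C4a, C5, C6, C7, C8, C8a) is a phloroglucinol: C5, C7 and C8a carry oxygen and alternate with C4a, C6 and C8. It is read as a three-acetate chain folded onto the C4a=C8a enol ether of a 2-aryl-2,3-dihydropyran-4-one and is opened at C4a–C5, with C5 traced back to a ketene carbon stored as a dioxinone.
2. Further cuts: O1–C8a (cyclodehydration of a hydroxy diketone), C4–C4a (Claisen acylation of a keto-dioxinone dianion by a Weinreb amide), C8–C8a (acetylation of the dioxinone dienolate) and the biaryl bond C3'–C8'' (Suzuki coupling).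
3. Forward order: apigenin supplies the finished flavone; the ring B piece is made, coupled and chain-extended; the heterocyclic ring C closes first, the carbocyclic ring A last; hydrogenolysis then frees four phenols.
4. Stereochemistry: C2 (S) comes from a Ru/(R)-BINAP hydrogenation of an aryl β-keto ester; it is carried as a silyl ether and then as the ring C–O bond, and no later step breaks a bond to it.

Key step: step 13

Remark: the biaryl axis is treated as freely rotating, since the target is defined only by the S configuration at C2 of the flavanone.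
Abbreviation: ArBn = 4-(benzyloxy)-3-[5,7-bis(benzyloxy)-2-(4-(benzyloxy)phenyl)-4-oxo-4H-chromen-8-yl]phenyl, attached through C1 of the phenyl ring.

**Route**

Step 1
Reactants: 1 apigenin
Product: 2 5,7-bis(benzyloxy)-2-[4-(benzyloxy)phenyl]-4H-chromen-4-one
Conditions: BnBr (4.5 equiv), K2CO3, DMF, 80 °C
Reagents that add atoms: benzyl bromide, BrCc1ccccc1
Why: Williamson etherification; the 7- and 4'-phenols alkylate readily and the hydrogen-bonded 5-OH should follow with excess bromide and heat, as is routine for perbenzylation of 5-hydroxyflavones.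

Step 2
Reactants: 2 5,7-bis(benzyloxy)-2-[4-(benzyloxy)phenyl]-4H-chromen-4-one
Product: 3 5,7-bis(benzyloxy)-2-[4-(benzyloxy)phenyl]-8-iodo-4H-chromen-4-one
Conditions: NIS (1.1 equiv), CF3CO2H (0.2 equiv), MeCN/CH2Cl2, 0 °C → rt, dark
Reagents that add atoms: N-iodosuccinimide, O=C1CCC(=O)N1I
Why: Electrophilic aromatic iodination of the phloroglucinol-type ring; with the 5-oxygen alkylated, C6 is shielded between two benzyloxy groups and attack is expected at C8, the regiochemistry known for fully O-alkylated 5,7-dioxygenated flavones.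

Step 3
Reactants: 4 1-(3-bromo-4-hydroxyphenyl)ethan-1-one
Product: 5 1-[4-(benzyloxy)-3-bromophenyl]ethan-1-one
Conditions: BnBr, K2CO3, acetone, reflux
Reagents that add atoms: benzyl bromide, BrCc1ccccc1
Why: Williamson etherification of an acidic para-acyl phenol.

Step 4
Reactants: 5 1-[4-(benzyloxy)-3-bromophenyl]ethan-1-one
Product: 6 ethyl 3-[4-(benzyloxy)-3-bromophenyl]-3-oxopropanoate
Conditions: NaH (2.5 equiv), (EtO)2CO, THF, reflux; AcOH, H2O
Reagents that add atoms: diethyl carbonate, CCOC(=O)OCC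
Why: Crossed Claisen condensation of the methyl ketone enolate with diethyl carbonate, driven to completion by deprotonation of the β-keto ester formed.

Step 5
Reactants: 6 ethyl 3-[4-(benzyloxy)-3-bromophenyl]-3-oxopropanoate
Product: 7 ethyl (3S)-3-[4-(benzyloxy)-3-bromophenyl]-3-hydroxypropanoate
Conditions: H2 (50 bar), [RuCl(p-cymene)((R)-BINAP)]Cl (1 mol %), EtOH, 50 °C
Reagents that add atoms: none
Why: Noyori asymmetric hydrogenation of a β-keto ester; the ester-chelated ketone on the (R)-BINAP ruthenium hydride is reduced from the face that turns acetoacetates into (R)-3-hydroxybutanoates, which for an aryl ketone is the (S)-carbinol, and this sets the only stereocentre of the target while aryl bromide and benzyl ether stay inert.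

Step 6
Reactants: 7 ethyl (3S)-3-[4-(benzyloxy)-3-bromophenyl]-3-hydroxypropanoate
Product: 8 ethyl (3S)-3-[4-(benzyloxy)-3-bromophenyl]-3-[(tert-butyldimethylsilyl)oxy]propanoate
Conditions: TBSCl, imidazole, DMF, rt
Reagents that add atoms: tert-butyldimethylsilyl chloride, CC(C)(C)[Si](C)(C)Cl
Why: Standard silylation of a secondary alcohol, which blocks retro-aldol and elimination pathways in the basic steps that follow.

Step 7
Reactants: 8 ethyl (3S)-3-[4-(benzyloxy)-3-bromophenyl]-3-[(tert-butyldimethylsilyl)oxy]propanoate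
Product: 9 (3S)-3-[4-(benzyloxy)-3-bromophenyl]-3-[(tert-butyldimethylsilyl)oxy]-N-methoxy-N-methylpropanamide
Conditions: MeNHOMe·HCl, iPrMgCl, THF, −20 → 0 °C
Reagents that add atoms: N,O-dimethylhydroxylamine hydrochloride, CNOC.Cl
Why: Weinreb amidation; the chloromagnesium amide formed in the flask aminolyses the ethyl ester at low temperature, where the electron-rich aryl bromide does not undergo halogen–magnesium exchange.

Step 8
Reactants: 9 (3S)-3-[4-(benzyloxy)-3-bromophenyl]-3-[(tert-butyldimethylsilyl)oxy]-N-methoxy-N-methylpropanamide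
Product: 10 (3S)-3-[4-(benzyloxy)-3-(4,4,5,5-tetramethyl-1,3,2-dioxaborolan-2-yl)phenyl]-3-[(tert-butyldimethylsilyl)oxy]-N-methoxy-N-methylpropanamide
Conditions: B2pin2, PdCl2(dppf)·CH2Cl2 (5 mol %), KOAc, 1,4-dioxane, 90 °C
Reagents that add atoms: bis(pinacolato)diboron, CC1(C)OB(B2OC(C)(C)C(C)(C)O2)OC1(C)C
Why: Miyaura borylation of an aryl bromide under weakly basic conditions that tolerate the amide and the silyl ether.

Step 9
Reactants: 3 5,7-bis(benzyloxy)-2-[4-(benzyloxy)phenyl]-8-iodo-4H-chromen-4-one; 10 (3S)-3-[4-(benzyloxy)-3-(4,4,5,5-tetramethyl-1,3,2-dioxaborolan-2-yl)phenyl]-3-[(tert-butyldimethylsilyl)oxy]-N-methoxy-N-methylpropanamide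
Product: 11 (3S)-3-ArBn-3-[(tert-butyldimethylsilyl)oxy]-N-methoxy-N-methylpropanamide
Conditions: Pd(OAc)2 (5 mol %), SPhos (10 mol %), K3PO4, PhMe/H2O (10:1), 90 °C
Reagents that add atoms: none
Why: Suzuki–Miyaura coupling forms the C3'–C8'' biaryl bond; a bulky biarylphosphine is chosen because the product is a tri-ortho-substituted biaryl.

Step 10
Reactants: 12 2,2,6-trimethyl-4H-1,3-dioxin-4-one
Product: 14 2,2-dimethyl-6-(2-oxopropyl)-4H-1,3-dioxin-4-one, via lithium dienolate 13 (not isolated)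
Conditions: 12 (2.0 equiv), LiN(SiMe3)2 (2.0 equiv), THF, −78 °C; AcCl (1.0 equiv), −78 °C; aq. NH4Cl
Reagents that add atoms: acetyl chloride, CC(=O)Cl
Why: Vinylogous Claisen acylation; the 6-methyl group is deprotonated to the extended dienolate, which is C-acylated at its terminus, with the second equivalent of dienolate taking up the acidic proton of the product.

Step 11
Reactants: 14 2,2-dimethyl-6-(2-oxopropyl)-4H-1,3-dioxin-4-one; 11 (3S)-3-ArBn-3-[(tert-butyldimethylsilyl)oxy]-N-methoxy-N-methylpropanamide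
Product: 16 6-[(6S)-6-ArBn-6-[(tert-butyldimethylsilyl)oxy]-2,4-dioxohexyl]-2,2-dimethyl-4H-1,3-dioxin-4-one, via dilithium dianion 15 (not isolated)
Conditions: 14 (2.0 equiv), LiN(iPr)2 (3.9 equiv), THF, −78 °C; then 11, −78 → −40 °C; aq. NH4Cl
Reagents that add atoms: none
Why: Claisen-type C-acylation of a 1,3-dicarbonyl dianion at its more basic terminal carbon by a Weinreb amide, whose chelated tetrahedral adduct persists until work-up and so prevents a second addition; no free amide base remains to attack the flavone.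

Step 12
Reactants: 16 6-[(6S)-6-ArBn-6-[(tert-butyldimethylsilyl)oxy]-2,4-dioxohexyl]-2,2-dimethyl-4H-1,3-dioxin-4-one
Product: 19 (2S)-2-ArBn-6-[(2,2-dimethyl-4-oxo-4H-1,3-dioxin-6-yl)methyl]-2,3-dihydro-4H-pyran-4-one, via hydroxy diketone 17 (not isolated), via cyclic hemiketal 18 (not isolated)
Conditions: HF·pyridine, THF, 0 °C → rt; then PPTS (0.2 equiv), 4 Å MS, CH2Cl2, rt
Reagents that add atoms: none
Why: Fluoride desilylation frees the hydroxyl, which closes by 6-exo-trig addition to the ketone next to the dioxinonylmethyl group, and mild acid dehydrates the hemiketal to the conjugated dihydropyranone; the C–O bond at the stereocentre is never broken, so the S configuration is kept.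

Step 13
Reactants: 19 (2S)-2-ArBn-6-[(2,2-dimethyl-4-oxo-4H-1,3-dioxin-6-yl)methyl]-2,3-dihydro-4H-pyran-4-one
Product: 23 (2S)-2-ArBn-5,7-dihydroxy-2,3-dihydro-4H-chromen-4-one, via acylketene 20 (not isolated), via dienylketene enol 21 (not isolated), via cyclohexadienone 22 (not isolated)
Conditions: dry degassed PhMe (0.002 M), 110 °C, slow addition of 19, argon sweep to carry off acetone
Reagents that add atoms: none
Why: Proposed new method: at 110 °C the dioxinone should lose acetone by retro-[4+2] to give acylketene 20, whose ketone enolises toward the pyranone to dienylketene 21, a 6π system made of the ketene C=C, the enol C=C and the pyranone C5=C6 enol ether; thermal disrotatory 6π-electrocyclisation (equally describable as C-acylation of the enol ether carbon by the ketene) joins the ketene carbon (future C5) to pyranone C5 (future C4a) to give cyclohexa-2,4-dienone 22, which aromatises by a proton shift to the 5,7-dihydroxy arene. The closest known reaction types are thermal acylketene generation from dioxinones with biomimetic aromatisation of polycarbonyl dioxinones, Claisen cyclisation of 3,5,7-triketo esters to acylphloroglucinols, and 6π-electrocyclisation of dienylketenes to phenols. The one ring closed is the six-membered carbocycle A, formed by 6π-electrocyclisation with C4a–C5 as the only new skeletal bond. No stereocentre is created (the sp3 C4a of 22 is lost on aromatisation), and C2 is only carried, because the medium is neutral and holds neither base nor acid that could open the ring by retro-oxa-Michael reaction. The step needs capture of the ketene at carbon within the molecule rather than at oxygen or by a second molecule: the oxygen that would lactonise an open-chain diketo-dioxinone to a 4-hydroxy-2-pyranone is here tied up as the ring ether O1, so the only six-membered closure within reach is on C5, while high dilution, slow addition, dry solvent and removal of acetone hold back ketene dimerisation, acylation of product phenols, hydrolysis and return to 19.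

Step 14
Reactants: 23 (2S)-2-ArBn-5,7-dihydroxy-2,3-dihydro-4H-chromen-4-one
Product: 24 (2S)-5,7-dihydroxy-2-{4-hydroxy-3-[5,7-dihydroxy-2-(4-hydroxyphenyl)-4-oxo-4H-chromen-8-yl]phenyl}-2,3-dihydro-4H-chromen-4-one (target)
Conditions: H2 (1 atm), Pd/C (10 wt %), THF/MeOH (1:1), rt, stopped when the benzyl ethers are consumed
Reagents that add atoms: none
Why: Hydrogenolysis of aryl benzyl ethers over palladium on carbon under neutral conditions, where the flavone C2=C3 bond and the flavanone C2–O1 bond are reduced much more slowly and C2 cannot epimerise.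

**Compound list**

1 | apigenin | O=c1cc(-c2ccc(O)cc2)oc2cc(O)cc(O)c12 | starting material
2 | 5,7-bis(benzyloxy)-2-[4-(benzyloxy)phenyl]-4H-chromen-4-one | O=c1cc(-c2ccc(OCc3ccccc3)cc2)oc2cc(OCc3ccccc3)cc(OCc3ccccc3)c12 | intermediate
3 | 5,7-bis(benzyloxy)-2-[4-(benzyloxy)phenyl]-8-iodo-4H-chromen-4-one | O=c1cc(-c2ccc(OCc3ccccc3)cc2)oc2c(I)c(OCc3ccccc3)cc(OCc3ccccc3)c12 | intermediate
4 | 1-(3-bromo-4-hydroxyphenyl)ethan-1-one | CC(=O)c1ccc(O)c(Br)c1 | starting material
5 | 1-[4-(benzyloxy)-3-bromophenyl]ethan-1-one | CC(=O)c1ccc(OCc2ccccc2)c(Br)c1 | intermediate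
6 | ethyl 3-[4-(benzyloxy)-3-bromophenyl]-3-oxopropanoate | CCOC(=O)CC(=O)c1ccc(OCc2ccccc2)c(Br)c1 | intermediate
7 | ethyl (3S)-3-[4-(benzyloxy)-3-bromophenyl]-3-hydroxypropanoate | CCOC(=O)C[C@H](O)c1ccc(OCc2ccccc2)c(Br)c1 | intermediate
8 | ethyl (3S)-3-[4-(benzyloxy)-3-bromophenyl]-3-[(tert-butyldimethylsilyl)oxy]propanoate | CCOC(=O)C[C@H](O[Si](C)(C)C(C)(C)C)c1ccc(OCc2ccccc2)c(Br)c1 | intermediate
9 | (3S)-3-[4-(benzyloxy)-3-bromophenyl]-3-[(tert-butyldimethylsilyl)oxy]-N-methoxy-N-methylpropanamide | CON(C)C(=O)C[C@H](O[Si](C)(C)C(C)(C)C)c1ccc(OCc2ccccc2)c(Br)c1 | intermediate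
10 | (3S)-3-[4-(benzyloxy)-3-(4,4,5,5-tetramethyl-1,3,2-dioxaborolan-2-yl)phenyl]-3-[(tert-butyldimethylsilyl)oxy]-N-methoxy-N-methylpropanamide | CON(C)C(=O)C[C@H](O[Si](C)(C)C(C)(C)C)c1ccc(OCc2ccccc2)c(B2OC(C)(C)C(C)(C)O2)c1 | intermediate
11 | (3S)-3-ArBn-3-[(tert-butyldimethylsilyl)oxy]-N-methoxy-N-methylpropanamide | CON(C)C(=O)C[C@H](O[Si](C)(C)C(C)(C)C)c1ccc(OCc2ccccc2)c(-c2c(OCc3ccccc3)cc(OCc3ccccc3)c3c(=O)cc(-c4ccc(OCc5ccccc5)cc4)oc23)c1 | intermediate
12 | 2,2,6-trimethyl-4H-1,3-dioxin-4-one | CC1=CC(=O)OC(C)(C)O1 | starting material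
13 | lithium 2,2-dimethyl-6-methylidene-6H-1,3-dioxin-4-olate (dienolate of 12) | C=C1C=C(O[Li])OC(C)(C)O1 | intermediate
14 | 2,2-dimethyl-6-(2-oxopropyl)-4H-1,3-dioxin-4-one | CC(=O)CC1=CC(=O)OC(C)(C)O1 | intermediate
15 | dilithium dianion of 14 (terminal enolate and ring dienolate) | C=C(O[Li])C=C1C=C(O[Li])OC(C)(C)O1 | intermediate
16 | 6-[(6S)-6-ArBn-6-[(tert-butyldimethylsilyl)oxy]-2,4-dioxohexyl]-2,2-dimethyl-4H-1,3-dioxin-4-one | CC1(C)OC(=O)C=C(CC(=O)CC(=O)C[C@H](O[Si](C)(C)C(C)(C)C)c2ccc(OCc3ccccc3)c(-c3c(OCc4ccccc4)cc(OCc4ccccc4)c4c(=O)cc(-c5ccc(OCc6ccccc6)cc5)oc34)c2)O1 | intermediate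
17 | 6-[(6S)-6-ArBn-6-hydroxy-2,4-dioxohexyl]-2,2-dimethyl-4H-1,3-dioxin-4-one | CC1(C)OC(=O)C=C(CC(=O)CC(=O)C[C@H](O)c2ccc(OCc3ccccc3)c(-c3c(OCc4ccccc4)cc(OCc4ccccc4)c4c(=O)cc(-c5ccc(OCc6ccccc6)cc5)oc34)c2)O1 | intermediate
18 | (6S)-6-ArBn-2-[(2,2-dimethyl-4-oxo-4H-1,3-dioxin-6-yl)methyl]-2-hydroxytetrahydro-4H-pyran-4-one (hemiketal carbon a mixture) | CC1(C)OC(=O)C=C(CC2(O)CC(=O)C[C@@H](c3ccc(OCc4ccccc4)c(-c4c(OCc5ccccc5)cc(OCc5ccccc5)c5c(=O)cc(-c6ccc(OCc7ccccc7)cc6)oc45)c3)O2)O1 | intermediate
19 | (2S)-2-ArBn-6-[(2,2-dimethyl-4-oxo-4H-1,3-dioxin-6-yl)methyl]-2,3-dihydro-4H-pyran-4-one | CC1(C)OC(=O)C=C(CC2=CC(=O)C[C@@H](c3ccc(OCc4ccccc4)c(-c4c(OCc5ccccc5)cc(OCc5ccccc5)c5c(=O)cc(-c6ccc(OCc7ccccc7)cc6)oc45)c3)O2)O1 | intermediate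
20 | 4-[(2S)-2-ArBn-4-oxo-2,3-dihydro-4H-pyran-6-yl]-3-oxobut-1-en-1-one (acylketene) | O=C=CC(=O)CC1=CC(=O)C[C@@H](c2ccc(OCc3ccccc3)c(-c3c(OCc4ccccc4)cc(OCc4ccccc4)c4c(=O)cc(-c5ccc(OCc6ccccc6)cc5)oc34)c2)O1 | intermediate
21 | enol of 20 with the ketene and the pyranone cis across the enol double bond (dienylketene) | O=C=C/C(O)=C\C1=CC(=O)C[C@@H](c2ccc(OCc3ccccc3)c(-c3c(OCc4ccccc4)cc(OCc4ccccc4)c4c(=O)cc(-c5ccc(OCc6ccccc6)cc5)oc34)c2)O1 | intermediate
22 | (2S)-2-ArBn-7-hydroxy-2,3-dihydro-4H-chromene-4,5(4aH)-dione (C4a transient, unassigned) | O=C1C[C@@H](c2ccc(OCc3ccccc3)c(-c3c(OCc4ccccc4)cc(OCc4ccccc4)c4c(=O)cc(-c5ccc(OCc6ccccc6)cc5)oc34)c2)OC2=CC(O)=CC(=O)C12 | intermediate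
23 | (2S)-2-ArBn-5,7-dihydroxy-2,3-dihydro-4H-chromen-4-one | O=C1C[C@@H](c2ccc(OCc3ccccc3)c(-c3c(OCc4ccccc4)cc(OCc4ccccc4)c4c(=O)cc(-c5ccc(OCc6ccccc6)cc5)oc34)c2)Oc2cc(O)cc(O)c21 | intermediate
24 | (2S)-5,7-dihydroxy-2-{4-hydroxy-3-[5,7-dihydroxy-2-(4-hydroxyphenyl)-4-oxo-4H-chromen-8-yl]phenyl}-2,3-dihydro-4H-chromen-4-one | O=C1C[C@@H](c2ccc(O)c(-c3c(O)cc(O)c4c(=O)cc(-c5ccc(O)cc5)oc34)c2)Oc2cc(O)cc(O)c21 | target

**Step count and risks**

Total steps: 14. Longest linear sequence: 11 steps (steps 3 to 9, then 11 to 14).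

Steps most likely to fail:

1. Step 13 (Proposed new method). The ketene may be consumed by dimerisation, by acylation of product phenols or by traces of water before the carbon–carbon closure occurs, or the enol ether carbon may prove too weak a nucleophile so that the ketene simply recombines with acetone. Fallback with known chemistry, from 19 back to 23: 19 is heated in toluene containing methanol, which intercepts the acylketene in the usual way and should give methyl 4-[(2S)-2-ArBn-4-oxo-2,3-dihydro-4H-pyran-6-yl]-3-oxobutanoate F1. Treatment of this ester with Mg(OMe)2 in MeOH at room temperature should then effect a Claisen (Dieckmann-type) cyclisation of the magnesium-chelated polyketo ester, the extended enolate acylating at pyranone C5, and aromatisation would deliver 23.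

2. Step 12. Ionisation at the para-benzyloxybenzylic C–O bond under acid may erode the enantiomeric purity or cause elimination, and aldol aromatisation of the open diketo-dioxinone to a resorcylate may compete with closure by oxygen. Fallback, from 11 back to 19: the silyl ether is removed before chain extension with nBu4NF/AcOH in THF to give (3S)-3-ArBn-3-hydroxy-N-methoxy-N-methylpropanamide F2. This hydroxy amide is added to an excess of dianion 15, the first equivalent forming the alkoxide, so that work-up gives hydroxy diketone 17 directly, in equilibrium with hemiketal 18. A catalytic amount of PPTS with 4 Å MS in CH2Cl2 then suffices for dehydration to 19, and the sensitive chain never meets a fluoride or a stronger acid.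

3. Step 11. The hindered dianion may act as a base, enolising the amide with E1cB loss of silanolate, or may add to the flavone carbonyl, and conversion may stall. Fallback, from 11 back to 16: the Weinreb amide is reduced with Cp2Zr(H)Cl in THF to (3S)-3-ArBn-3-[(tert-butyldimethylsilyl)oxy]propanal F3. Aldol addition of dianion 15 to this much more electrophilic aldehyde at −78 °C should give 6-[(6S)-6-ArBn-6-[(tert-butyldimethylsilyl)oxy]-4-hydroxy-2-oxohexyl]-2,2-dimethyl-4H-1,3-dioxin-4-one F4 as a mixture at the new carbinol. Oxidation of this β-hydroxy ketone with Dess–Martin periodinane in CH2Cl2 then converges on diketone 16.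

Further compounds
F1 | step 13 | methyl 4-[(2S)-2-ArBn-4-oxo-2,3-dihydro-4H-pyran-6-yl]-3-oxobutanoate | COC(=O)CC(=O)CC1=CC(=O)C[C@@H](c2ccc(OCc3ccccc3)c(-c3c(OCc4ccccc4)cc(OCc4ccccc4)c4c(=O)cc(-c5ccc(OCc6ccccc6)cc5)oc34)c2)O1
F2 | step 12 | (3S)-3-ArBn-3-hydroxy-N-methoxy-N-methylpropanamide | CON(C)C(=O)C[C@H](O)c1ccc(OCc2ccccc2)c(-c2c(OCc3ccccc3)cc(OCc3ccccc3)c3c(=O)cc(-c4ccc(OCc5ccccc5)cc4)oc23)c1
F3 | step 11 | (3S)-3-ArBn-3-[(tert-butyldimethylsilyl)oxy]propanal | O=CC[C@H](O[Si](C)(C)C(C)(C)C)c1ccc(OCc2ccccc2)c(-c2c(OCc3ccccc3)cc(OCc3ccccc3)c3c(=O)cc(-c4ccc(OCc5ccccc5)cc4)oc23)c1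
F4 | step 11 | 6-[(6S)-6-ArBn-6-[(tert-butyldimethylsilyl)oxy]-4-hydroxy-2-oxohexyl]-2,2-dimethyl-4H-1,3-dioxin-4-one (C4 of the hexyl chain a mixture) | CC1(C)OC(=O)C=C(CC(=O)CC(O)C[C@H](O[Si](C)(C)C(C)(C)C)c2ccc(OCc3ccccc3)c(-c3c(OCc4ccccc4)cc(OCc4ccccc4)c4c(=O)cc(-c5ccc(OCc6ccccc6)cc5)oc34)c2)O1
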